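Diyne 1 and iodoaniline 2 are joined to diamine 3 and masked as bis(trifluoroacetanilide) 4, a dimethylsilane carrying two (2-amido-4-bromophenyl)ethynyl arms. One oxidative palladium step should then form both N1–C2 bonds and the C3–C3' bond, closing the two pyrrole rings and, through the silicon bridge, a five-membered silole ring (5, then 6). The disconnection exploits the fact that in the target the brominated carbons C2 and C2' of the pyrrole rings flank the C3–C3' bond: one SiMe2 group can tie them together during ring formation and is afterwards exchanged at both C2–Si bonds for bromine, giving 7.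

Key step: step 3

Remark on the design: the nitrogens enter the oxidative step as trifluoroacetamides, because free arylamines add to benzoquinone and bind Pd(OAc)2, and the acidified N–H favours closure through nitrogen. The acyl groups are removed in the work-up of the same step.

Remark on regiochemistry: the bromine para to the alkyne-bearing carbon of each aryl ring becomes C6 of each indole, as the target requires. The target has no stereocenter.

Assumption: each twofold step is run to full conversion in one operation, so singly reacted species are treated as stages of that reaction and are not numbered.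

Step 1
Reactants: 1 diethynyldimethylsilane; 2 5-bromo-2-iodoaniline (2.1 equiv)
Product: 3 bis[(2-amino-4-bromophenyl)ethynyl]dimethylsilane
Conditions: PdCl2(PPh3)2 (3 mol%), CuI (3 mol%), Et3N/THF (degassed), rt
Reagents that add atoms: none
Why: Sonogashira coupling, in which oxidative addition of zerovalent palladium into C–I at room temperature is far faster than into C–Br, so each terminal alkyne of 1 is arylated once while the bromides, the free amines and the alkynyl–silicon bonds should survive the fluoride- and alkoxide-free amine medium.

Step 2
Reactants: 3 bis[(2-amino-4-bromophenyl)ethynyl]dimethylsilane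
Product: 4 bis{[4-bromo-2-(2,2,2-trifluoroacetamido)phenyl]ethynyl}dimethylsilane
Conditions: (CF3CO)2O (2.4 equiv), pyridine, CH2Cl2, 0 °C
Reagents that add atoms: trifluoroacetic anhydride, O=C(OC(=O)C(F)(F)F)C(F)(F)F
Why: N-acylation of the two anilines by the anhydride with pyridine as acid scavenger, which masks the amines for step 3 and should spare the alkynyl–silicon bonds in the buffered, non-nucleophilic medium.

Step 3
Reactants: 4 bis{[4-bromo-2-(2,2,2-trifluoroacetamido)phenyl]ethynyl}dimethylsilane
Product: 6 6,6'-dibromo-1H,1'H-3,3'-biindole bridged at C2 and C2' by SiMe2 (diindolo-fused silole), via bis(trifluoroacetyl)silole 5 (not isolated)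
Conditions: Pd(OAc)2 (10 mol%), 1,4-benzoquinone (1.2 equiv), 3 Å MS, MeCN (0.01 M), 50 °C; then filter, Et3N, MeOH, rt
Reagents that add atoms: none
Why: Proposed new method: acetate-assisted anti attack of each trifluoroacetamide nitrogen on its Pd(OAc)2-activated silylalkyne (5-endo-dig, the only geometrically possible mode, so the silicon-bearing carbon becomes C2) should give two indol-3-yl–palladium bonds that meet, directly or by transfer between two palladium centres, in a six-membered 1-pallada-4-silacyclohexa-2,5-diene; C(sp2)–C(sp2) reductive elimination then forms C3–C3' and contracts this ring to the silole, and benzoquinone with the released acetic acid returns zerovalent palladium to divalent palladium. The closest known reaction type is the intermolecular cyclization–homocoupling of 2-alkynylanilides to 3,3'-biindoles under divalent palladium, here made intramolecular by the SiMe2 tether. Ring closures: both pyrrole rings by 5-endo-dig aminopalladation, the silole by reductive elimination from the palladacycle; no stereocenter is formed. The step needs attack through nitrogen and not oxygen of the amide, which the acidity of the CF3CO–NH group should secure, and C–C coupling faster than protodepalladation or coupling between molecules, which the placement of both alkynes on one silicon, high dilution and the absence of strong acid or base should secure. The aryl bromides and the alkynyl–silicon bonds should survive because no phosphine-bound zerovalent palladium, fluoride or alkoxide is present during the palladium stage, and Et3N/MeOH afterwards removes the labile N-trifluoroacetyl groups of 5 without touching the C2–Si bonds.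

Step 4
Reactants: 6 6,6'-dibromo-1H,1'H-3,3'-biindole bridged at C2 and C2' by SiMe2
Product: 7 2,2',6,6'-tetrabromo-1H,1'H-3,3'-biindole
Conditions: NBS (2.05 equiv), THF, −78 → 0 °C, dark; aq. Na2S2O3/NaHCO3
Reagents that add atoms: N-bromosuccinimide, O=C1CCC(=O)N1Br
Why: Electrophilic ipso-bromodesilylation of 2-silylindoles, in which bromine enters at the silicon-bearing C2 through a cation stabilized beta to silicon and silicon is lost, once at C2 and once at C2', so the silole opens and silicon leaves as a silanediol on aqueous work-up while no free C2–H or C3–H competes and the 6-bromo groups deactivate the benzo rings.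

Compound list
1 | diethynyldimethylsilane | C[Si](C)(C#C)C#C | starting material
2 | 5-bromo-2-iodoaniline | Nc1cc(Br)ccc1I | starting material
3 | bis[(2-amino-4-bromophenyl)ethynyl]dimethylsilane | C[Si](C)(C#Cc1ccc(Br)cc1N)C#Cc1ccc(Br)cc1N | intermediate
4 | bis{[4-bromo-2-(2,2,2-trifluoroacetamido)phenyl]ethynyl}dimethylsilane | C[Si](C)(C#Cc1ccc(Br)cc1NC(=O)C(F)(F)F)C#Cc1ccc(Br)cc1NC(=O)C(F)(F)F | intermediate
5 | 6,6'-dibromo-1,1'-bis(trifluoroacetyl)-3,3'-biindole bridged at C2 and C2' by SiMe2 (not isolated) | C[Si]1(C)c2n(C(=O)C(F)(F)F)c3cc(Br)ccc3c2-c2c1n(C(=O)C(F)(F)F)c1cc(Br)ccc21 | intermediate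
6 | 6,6'-dibromo-1H,1'H-3,3'-biindole bridged at C2 and C2' by SiMe2 (diindolo-fused silole; silole ring Si, C2, C3, C3', C2') | C[Si]1(C)c2[nH]c3cc(Br)ccc3c2-c2c1[nH]c1cc(Br)ccc21 | intermediate
7 | 2,2',6,6'-tetrabromo-1H,1'H-3,3'-biindole | Brc1ccc2c(-c3c(Br)[nH]c4cc(Br)ccc34)c(Br)[nH]c2c1 | target

Total step count: 4
Longest linear sequence: 4 steps (1/2 → 3 → 4 → 6 → 7)

Steps most likely to fail

Step 3. The first indol-3-yl–palladium bond may be protonated before the second ring closes. An alkynyl group may also pass from silicon to palladium, or coupling may occur between molecules, so that C3–C3' is not formed within one molecule. The fallback uses known chemistry without the silicon tether and sets out from 3. KOtBu in NMP at rt cleaves both alkynyl–silicon bonds and cyclizes each 2-alkynylaniline (base-mediated 5-endo-dig hydroamination), giving two equivalents of 6-bromo-1H-indole F1. Base-catalysed addition (Et2NH, EtOH, rt) of F1 through C3 to the ketone of purchased 6-bromoisatin F2 gives racemic 6-bromo-3-(6-bromo-1H-indol-3-yl)-3-hydroxyindolin-2-one F3. BH3·THF at reflux reduces the hydroxy-lactam with aromatization to 6,6'-dibromo-1H,1'H-3,3'-biindole F4. NBS (2 equiv, THF, −78 °C) then brominates C2 and C2', the only open pyrrole positions, and the sequence comes back to the route at 7.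

Step 4. The N-bromo reagent may oxidize the electron-rich N–H bis-indole (3-bromoindolenine formation, then oxindole on work-up) or brominate the benzo rings, or cleavage may stall after the first C2–Si bond. The fallback sets out from 6. Boc2O with catalytic DMAP in MeCN gives the di-tert-butyl 1,1'-dicarboxylate of the silole-bridged 6,6'-dibromo-3,3'-biindole F5, whose carbamate nitrogens no longer allow N-bromination or indolenine formation. Br2 (2 equiv, CH2Cl2, −78 °C) should then cleave both C2–Si bonds by ipso-substitution to di-tert-butyl 2,2',6,6'-tetrabromo-3,3'-biindole-1,1'-dicarboxylate F6. K2CO3 in MeOH/THF removes both carbamates, and the sequence comes back to the route at 7.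

Step 1. The alkynyl–silicon bonds may be cleaved, or the diyne may undergo copper-mediated oxidative coupling, during the two arylations, or the reaction may stall after the first arylation. The fallback makes the C(sp)–Si bonds last, by substitution at silicon, and sets out from 2. Sonogashira coupling with trimethylsilylacetylene (PdCl2(PPh3)2, CuI, Et3N, rt) gives 5-bromo-2-[(trimethylsilyl)ethynyl]aniline F7. K2CO3 in MeOH gives 5-bromo-2-ethynylaniline F8, and (CF3CO)2O/pyridine gives N-(5-bromo-2-ethynylphenyl)-2,2,2-trifluoroacetamide F9. Double deprotonation of F9 with EtMgBr (2.1 equiv, THF, 0 °C to rt; N–H first, then C–H), then Me2SiCl2 (0.5 equiv) and aqueous NH4Cl, should give 4, where the sequence comes back to the route; step 2 is then not needed.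

Further compounds
F1 | step 3 | 6-bromo-1H-indole | Brc1ccc2cc[nH]c2c1
F2 | step 3 | 6-bromoisatin (purchased building block of the fallback) | O=C1Nc2cc(Br)ccc2C1=O
F3 | step 3 | racemic 6-bromo-3-(6-bromo-1H-indol-3-yl)-3-hydroxyindolin-2-one | O=C1Nc2cc(Br)ccc2C1(O)c1c[nH]c2cc(Br)ccc12
F4 | step 3 | 6,6'-dibromo-1H,1'H-3,3'-biindole | Brc1ccc2c(c1)[nH]cc2-c1c[nH]c2cc(Br)ccc12
F5 | step 4 | di-tert-butyl 1,1'-dicarboxylate of 6,6'-dibromo-3,3'-biindole bridged at C2 and C2' by SiMe2 | C[Si]1(C)c2n(C(=O)OC(C)(C)C)c3cc(Br)ccc3c2-c2c1n(C(=O)OC(C)(C)C)c1cc(Br)ccc21
F6 | step 4 | di-tert-butyl 2,2',6,6'-tetrabromo-3,3'-biindole-1,1'-dicarboxylate | CC(C)(C)OC(=O)n1c(Br)c(-c2c(Br)n(C(=O)OC(C)(C)C)c3cc(Br)ccc23)c2ccc(Br)cc21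
F7 | step 1 | 5-bromo-2-[(trimethylsilyl)ethynyl]aniline | C[Si](C)(C)C#Cc1ccc(Br)cc1N
F8 | step 1 | 5-bromo-2-ethynylaniline | C#Cc1ccc(Br)cc1N
F9 | step 1 | N-(5-bromo-2-ethynylphenyl)-2,2,2-trifluoroacetamide | C#Cc1ccc(Br)cc1NC(=O)C(F)(F)F
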